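**Retrosynthetic overview** (target ring numbering: O1, C2 pentyl, C3 O-laurate, C4 CH2, C5 side chain, C1' carbinol)
- The C1' carbinol comes from hydride reduction of a C1' ketone; that ketone comes from decarboxylative acylation of a C5 carboxylic acid with dec-9-enoyl chloride, which sets C5 trans to C2 and C3.
- The laurate is not made by acylation: it is the Baeyer–Villiger image of a C3 dodecanoyl ketone.
- Key disconnection: C4–C5 and C2–C3 are made together, with the oxolane (the only ring), by a Prins cyclization–pinacol rearrangement between benzyl glyoxylate and the vinyl 1,2-diol C5H11CH(OH)–C(OH)(C11H23)–CH=CH2.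
- The diol comes from methyl (S)-glycidate (source of C2) by butyl, undecyl and vinyl Grignard additions.
- Enabling feature: ring carbon C3 carries an acyloxy oxygen and lies between the unsubstituted ring carbon C4 and the pentyl-bearing ether carbon C2; an O-acyl on C3 is the Baeyer–Villiger image of a C3 acyl, and a 3-acyl oxolane with a free C4 methylene is what a vinyl carbinol next to a secondary ether carbon gives by Prins–pinacol.

Key step: step 5

Assumption: benzyl glyoxylate, methyl (S)-glycidate, dec-9-enoic acid and the three Grignard reagents are taken as commercial; the C5 epimers formed in step 5 are carried as a mixture through steps 6 and 7, because C5 becomes a planar radical in step 9.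

Step 1
Reactants: 1 methyl (2S)-oxirane-2-carboxylate; 2 n-butylmagnesium bromide
Product: 3 methyl (2S)-2-hydroxyheptanoate
Conditions: CuBr·SMe2 (10 mol%), THF, −78 → −40 °C; then aq. NH4Cl
Reagents that add atoms: none
Why: Copper-catalysed Grignard opening of the glycidic ester (organocuprate epoxide opening) should occur by SN2 attack at the unsubstituted epoxide carbon, so the C–O bond at the stereocentre is untouched and the (S) centre is carried into the α-hydroxy ester.

Step 2
Reactants: 3 methyl (2S)-2-hydroxyheptanoate
Product: 4 (2S)-2-hydroxy-N-methoxy-N-methylheptanamide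
Conditions: MeNH(OMe)·HCl, i-PrMgCl, THF, −20 → 0 °C
Reagents that add atoms: N,O-dimethylhydroxylamine hydrochloride, Cl.CNOC
Why: Weinreb amide formation by aminolysis of the ester with the magnesium amide should proceed at low temperature with the hydroxyl held as its magnesium alkoxide, which leaves the α-stereocentre intact.

Step 3
Reactants: 4 (2S)-2-hydroxy-N-methoxy-N-methylheptanamide; 5 undecylmagnesium bromide
Product: 6 (6S)-6-hydroxyoctadecan-7-one
Conditions: C11H23MgBr (2.5 equiv), THF, 0 °C; then cold aq. NH4Cl
Reagents that add atoms: none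
Why: Weinreb ketone synthesis, in which the Grignard reagent adds once to give a stable magnesium chelate that releases the ketone only on work-up, while the α-centre sits next to an alkoxide and should not be enolised.

Step 4
Reactants: 6 (6S)-6-hydroxyoctadecan-7-one; 7 vinylmagnesium bromide
Product: 8 (6S,7RS)-7-ethenyloctadecane-6,7-diol
Conditions: CH2=CHMgBr (3 equiv), THF, −78 → 0 °C; then aq. NH4Cl
Reagents that add atoms: none
Why: Chelation-controlled Grignard addition to the α-alkoxido ketone gives the tertiary allylic alcohol, and the ratio at the new carbinol carbon is of no consequence because this carbon becomes a carbonyl carbon in step 5.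

Step 5
Reactants: 8 (6S,7RS)-7-ethenyloctadecane-6,7-diol; 9 benzyl glyoxylate (benzyl 2-oxoacetate)
Product: 11 benzyl (2RS,4S,5S)-4-dodecanoyl-5-pentyloxolane-2-carboxylate, via dioxolane acetal 10 (not isolated)
Conditions: 9 (1.3 equiv), BF3·OEt2 (promoter), CH2Cl2, −40 → −20 °C
Reagents that add atoms: none
Why: BF3 converts the hemiacetal/acetal 10 into the oxocarbenium ion on the secondary oxygen, whose carbon is attacked by the terminal carbon of the vinyl group in a chair-like Prins closure (target bond C4–C5), and the cation that develops next to the tertiary carbinol is quenched by a pinacol 1,2-shift of the pentyl-bearing carbon (target bond C2–C3), which turns the carbinol carbon into the dodecanoyl ketone. The closest known reaction type is the Prins cyclization–pinacol rearrangement of allylic 1,2-diols with aldehydes to cis-3-acyl tetrahydrofurans, used there with a later Baeyer–Villiger step to reach 3-acyloxy tetrahydrofurans. The only ring is closed 6-endo-trig as an oxane cation and delivered as the five-membered oxolane by ring contraction. Target C2 keeps the diol configuration because the migrating carbon shifts with retention; target C3 is set cis to pentyl because pentyl sits equatorial in the chair and the shift is suprafacial onto the adjacent cationic carbon; the carboxylate-bearing carbon (expected cis) need not be controlled because it is reset in step 9. The step needs ionisation toward the non-allylic oxygen, which is secured because the alternative oxocarbenium ion cannot cyclise and returns to the acetal. It is stereoconvergent, since both tertiary-carbinol epimers and both acetal epimers lead to the same product once the carbinol carbon becomes the sp2 carbonyl, and low temperature should keep the kinetic cis ketone from epimerising.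

Step 6
Reactants: 11 benzyl (2RS,4S,5S)-4-dodecanoyl-5-pentyloxolane-2-carboxylate
Product: 12 benzyl (2RS,4S,5S)-4-(dodecanoyloxy)-5-pentyloxolane-2-carboxylate
Conditions: mCPBA (3 equiv), NaHCO3, CH2Cl2, 23 °C
Reagents that add atoms: 3-chloroperbenzoic acid, OOC(=O)c1cccc(Cl)c1
Why: Baeyer–Villiger oxidation, in which the secondary ring carbon should migrate from the Criegee intermediate in preference to the primary undecyl chain and with retention, so the cis ketone becomes the cis laurate; no alkene is present at this stage.

Step 7
Reactants: 12 benzyl (2RS,4S,5S)-4-(dodecanoyloxy)-5-pentyloxolane-2-carboxylate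
Product: 13 (2RS,4S,5S)-4-(dodecanoyloxy)-5-pentyloxolane-2-carboxylic acid
Conditions: H2 (1 atm), Pd/C (10 wt%), EtOAc, 23 °C
Reagents that add atoms: none
Why: Hydrogenolysis of the benzyl ester over palladium frees the α-alkoxy acid without touching the alkyl laurate.

Step 8
Reactants: 14 dec-9-enoic acid
Product: 15 dec-9-enoyl chloride
Conditions: (COCl)2, DMF (cat.), CH2Cl2, 0 → 23 °C
Reagents that add atoms: oxalyl chloride, ClC(=O)C(=O)Cl
Why: Acid chloride formation through the Vilsmeier-type chloroiminium species is mild enough to leave the terminal alkene untouched.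

Step 9
Reactants: 13 (2RS,4S,5S)-4-(dodecanoyloxy)-5-pentyloxolane-2-carboxylic acid; 15 dec-9-enoyl chloride
Product: 17 (2S,3S,5R)-5-(dec-9-enoyl)-2-pentyloxolan-3-yl dodecanoate, via mixed anhydride 16 (not isolated)
Conditions: Ir[dF(CF3)ppy]2(dtbbpy)PF6 (1 mol%), NiCl2·glyme (5 mol%), dtbbpy (5 mol%), DBU (1.1 equiv), 1,4-dioxane, blue LEDs, 23 °C
Reagents that add atoms: none
Why: Nickel/photoredox decarboxylative acylation (CO2 extrusion–recombination of a mixed anhydride), in which zerovalent nickel inserts into 16, photocatalytic oxidation of the α-alkoxy carboxylate expels CO2, and the planar C5 radical should be captured by the acyl-nickel species on the ring face opposite the cis pentyl and acyloxy groups, which erases the C5 mixture and sets C5 trans to both.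

Step 10
Reactants: 17 (2S,3S,5R)-5-(dec-9-enoyl)-2-pentyloxolan-3-yl dodecanoate
Product: 18 (2S,3S,5R)-5-[(1R)-1-hydroxydec-9-en-1-yl]-2-pentyloxolan-3-yl dodecanoate
Conditions: LiBH(s-Bu)3 (1.2 equiv), THF, −78 °C; then H2O, 0 °C
Reagents that add atoms: none
Why: Felkin–Anh reduction of the α-alkoxy ketone by the bulky hydride (ring oxygen anti to the incoming hydride) should give the (R)-carbinol, threo to C5, and at −78 °C the reagent should not reduce the ester or touch the alkene.

**Compound list**
1 | methyl (2S)-oxirane-2-carboxylate | COC(=O)[C@@H]1CO1 | starting material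
2 | n-butylmagnesium bromide | CCCC[Mg]Br | starting material
3 | methyl (2S)-2-hydroxyheptanoate | CCCCC[C@H](O)C(=O)OC | intermediate
4 | (2S)-2-hydroxy-N-methoxy-N-methylheptanamide | CCCCC[C@H](O)C(=O)N(C)OC | intermediate
5 | undecylmagnesium bromide | CCCCCCCCCCC[Mg]Br | starting material
6 | (6S)-6-hydroxyoctadecan-7-one | CCCCC[C@H](O)C(=O)CCCCCCCCCCC | intermediate
7 | vinylmagnesium bromide | C=C[Mg]Br | starting material
8 | (6S,7RS)-7-ethenyloctadecane-6,7-diol | CCCCC[C@H](O)C(O)(C=C)CCCCCCCCCCC | intermediate
9 | benzyl glyoxylate (benzyl 2-oxoacetate) | O=CC(=O)OCc1ccccc1 | starting material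
10 | benzyl (2RS,4RS,5S)-4-ethenyl-5-pentyl-4-undecyl-1,3-dioxolane-2-carboxylate | O=C(OCc1ccccc1)C1O[C@@H](CCCCC)C(C=C)(CCCCCCCCCCC)O1 | intermediate
11 | benzyl (2RS,4S,5S)-4-dodecanoyl-5-pentyloxolane-2-carboxylate | O=C(OCc1ccccc1)C1C[C@H](C(=O)CCCCCCCCCCC)[C@H](CCCCC)O1 | intermediate
12 | benzyl (2RS,4S,5S)-4-(dodecanoyloxy)-5-pentyloxolane-2-carboxylate | O=C(OCc1ccccc1)C1C[C@H](OC(=O)CCCCCCCCCCC)[C@H](CCCCC)O1 | intermediate
13 | (2RS,4S,5S)-4-(dodecanoyloxy)-5-pentyloxolane-2-carboxylic acid | OC(=O)C1C[C@H](OC(=O)CCCCCCCCCCC)[C@H](CCCCC)O1 | intermediate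
14 | dec-9-enoic acid | C=CCCCCCCCC(=O)O | starting material
15 | dec-9-enoyl chloride | C=CCCCCCCCC(=O)Cl | intermediate
16 | dec-9-enoic (2RS,4S,5S)-4-(dodecanoyloxy)-5-pentyloxolane-2-carboxylic anhydride | C=CCCCCCCCC(=O)OC(=O)C1C[C@H](OC(=O)CCCCCCCCCCC)[C@H](CCCCC)O1 | intermediate
17 | (2S,3S,5R)-5-(dec-9-enoyl)-2-pentyloxolan-3-yl dodecanoate | C=CCCCCCCCC(=O)[C@H]1C[C@H](OC(=O)CCCCCCCCCCC)[C@H](CCCCC)O1 | intermediate
18 | (2S,3S,5R)-5-[(1R)-1-hydroxydec-9-en-1-yl]-2-pentyloxolan-3-yl dodecanoate | C=CCCCCCCC[C@@H](O)[C@H]1C[C@H](OC(=O)CCCCCCCCCCC)[C@H](CCCCC)O1 | target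

**Step count**
Total steps: 10. Longest linear sequence: 9 (steps 1 to 7, then 9 and 10; step 8 is a one-step side branch).

**Steps most likely to fail**

Step 5. The oxocarbenium ion next to the ester is electron-poor, so heterolysis of the tertiary allylic C–O bond (allyl cation formation, elimination) may outrun productive ionisation, or the reaction may stall at the acetal. The fallback sets out from 8 and comes back at 13; it uses (benzyloxy)acetaldehyde, whose oxocarbenium ion is less destabilised and which has the closest precedent in this reaction class. Diol 8 and (benzyloxy)acetaldehyde under BF3·OEt2 (CH2Cl2, −23 °C) would pass through (2RS,4RS,5S)-2-[(benzyloxy)methyl]-4-ethenyl-5-pentyl-4-undecyl-1,3-dioxolane F1, which is not isolated, to 1-[(2S,3S,5RS)-5-[(benzyloxy)methyl]-2-pentyloxolan-3-yl]dodecan-1-one F2. Baeyer–Villiger oxidation with mCPBA and NaHCO3 would give (2S,3S,5RS)-5-[(benzyloxy)methyl]-2-pentyloxolan-3-yl dodecanoate F3. Hydrogenolysis (H2, Pd(OH)2/C, EtOAc) would give (2S,3S,5RS)-5-(hydroxymethyl)-2-pentyloxolan-3-yl dodecanoate F4, and oxidation with TEMPO and PhI(OAc)2 in MeCN/H2O would give acid 13.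

Step 9. Facial selectivity in the capture of the C5 radical may be poor, the amine base may epimerise the α-alkoxy ketone at C5, or oxidative addition into the mixed anhydride may be unproductive. The fallback sets out from 13 and 14 and comes back at 17; it replaces the photochemical, base-mediated coupling by a thermal, base-free reductive coupling of two activated esters. Acid 13 with N-hydroxyphthalimide, N,N'-diisopropylcarbodiimide and catalytic DMAP would give 1,3-dioxoisoindol-2-yl (2RS,4S,5S)-4-(dodecanoyloxy)-5-pentyloxolane-2-carboxylate F5. Acid 14 with 2,2'-dipyridyl disulfide and PPh3 would give S-(pyridin-2-yl) dec-9-enethioate F6. Coupling of the two (NiCl2·glyme, dtbbpy, Zn, THF, 23 °C) would give ketone 17 under neutral conditions. The stereochemical argument is the same steric one as in the main step, so this fallback removes the base and the photochemistry but does not add a new control element. If both C5 epimers of 17 form, they would be separated and the unwanted one re-equilibrated with DBU and recycled.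

Step 6. The primary undecyl group may migrate in competition with the ring carbon, or enolisation next to the ketone may erode the cis relation before oxygen insertion. The fallback sets out from 4 and comes back at 12; it runs the sequence in the acetyl series, where methyl does not migrate, and installs the laurate afterwards. Amide 4 with MeMgBr (THF, 0 °C) would give (3S)-3-hydroxyoctan-2-one F7, and vinylmagnesium bromide would give (3RS,4S)-3-methylnon-1-ene-3,4-diol F8. Condensation with 9 under BF3·OEt2 would pass through benzyl (2RS,4RS,5S)-4-ethenyl-4-methyl-5-pentyl-1,3-dioxolane-2-carboxylate F9, which is not isolated, to benzyl (2RS,4S,5S)-4-acetyl-5-pentyloxolane-2-carboxylate F10. mCPBA would give benzyl (2RS,4S,5S)-4-acetoxy-5-pentyloxolane-2-carboxylate F11. K2CO3 in benzyl alcohol would remove the acetyl group while keeping the benzyl ester, giving benzyl (2RS,4S,5S)-4-hydroxy-5-pentyloxolane-2-carboxylate F12. Dodecanoyl chloride, pyridine and catalytic DMAP would then give 12.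

Further compounds
F1 | step 5 | (2RS,4RS,5S)-2-[(benzyloxy)methyl]-4-ethenyl-5-pentyl-4-undecyl-1,3-dioxolane | c1ccccc1COCC1O[C@@H](CCCCC)C(C=C)(CCCCCCCCCCC)O1
F2 | step 5 | 1-[(2S,3S,5RS)-5-[(benzyloxy)methyl]-2-pentyloxolan-3-yl]dodecan-1-one | c1ccccc1COCC1C[C@H](C(=O)CCCCCCCCCCC)[C@H](CCCCC)O1
F3 | step 5 | (2S,3S,5RS)-5-[(benzyloxy)methyl]-2-pentyloxolan-3-yl dodecanoate | c1ccccc1COCC1C[C@H](OC(=O)CCCCCCCCCCC)[C@H](CCCCC)O1
F4 | step 5 | (2S,3S,5RS)-5-(hydroxymethyl)-2-pentyloxolan-3-yl dodecanoate | OCC1C[C@H](OC(=O)CCCCCCCCCCC)[C@H](CCCCC)O1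
F5 | step 9 | 1,3-dioxoisoindol-2-yl (2RS,4S,5S)-4-(dodecanoyloxy)-5-pentyloxolane-2-carboxylate | O=C(ON1C(=O)c2ccccc2C1=O)C1C[C@H](OC(=O)CCCCCCCCCCC)[C@H](CCCCC)O1
F6 | step 9 | S-(pyridin-2-yl) dec-9-enethioate | C=CCCCCCCCC(=O)Sc1ccccn1
F7 | step 6 | (3S)-3-hydroxyoctan-2-one | CCCCC[C@H](O)C(C)=O
F8 | step 6 | (3RS,4S)-3-methylnon-1-ene-3,4-diol | CCCCC[C@H](O)C(C)(O)C=C
F9 | step 6 | benzyl (2RS,4RS,5S)-4-ethenyl-4-methyl-5-pentyl-1,3-dioxolane-2-carboxylate | O=C(OCc1ccccc1)C1O[C@@H](CCCCC)C(C)(C=C)O1
F10 | step 6 | benzyl (2RS,4S,5S)-4-acetyl-5-pentyloxolane-2-carboxylate | O=C(OCc1ccccc1)C1C[C@H](C(C)=O)[C@H](CCCCC)O1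
F11 | step 6 | benzyl (2RS,4S,5S)-4-acetoxy-5-pentyloxolane-2-carboxylate | O=C(OCc1ccccc1)C1C[C@H](OC(C)=O)[C@H](CCCCC)O1
F12 | step 6 | benzyl (2RS,4S,5S)-4-hydroxy-5-pentyloxolane-2-carboxylate | O=C(OCc1ccccc1)C1C[C@H](O)[C@H](CCCCC)O1
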